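**Assumptions (one line each)**
- The SMILES corresponds to (5R,8R,9R,10S)-5,8-di-epi-ilimaquinone: a cis-fused decalin with 5-CH3, 10-H, 9-CH2Ar and 8-CH3 on one face (called α here) and 9-CH3 on the other (β). Ilimaquinone numbering is used: C4 bears the exocyclic CH2, C5 the angular CH3.
- Commercial ketoreductase screening panels and 4,6-dibromoresorcinol are treated as purchasable.
- This route is a design from first principles and has not been run; selectivities are predicted, not measured.

**Retrosynthetic overview**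
1. Quinone last: oxidation of a symmetric 2,6-dihydroxy-3,5-dimethoxybenzyl arene (only one product possible); C4=CH2 by Wittig just before.
2. C8: hydroxyl-directed hydrogenation of C8=CH2 from a 9β-CH2OH, which is then deoxygenated to the 9β-CH3.
3. C9 and C10: convex-face benzylation of a cis-fused β-keto ester, itself from syn-hydrogenation of an enone ester.
4. Ring B is closed onto ring A by Roskamp homologation and intramolecular Knoevenagel condensation.
5. Ring A and C5: ketoreductase desymmetrisation of achiral 2-allyl-2-methylcyclohexane-1,3-dione. Ring order: A (purchased) → B → quinone.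

Ar(MOM) = 3,5-dimethoxy-2,6-bis(methoxymethoxy)phenyl.

---

**Step 1**
Reactants: 1, 2-methylcyclohexane-1,3-dione; 2, allyl bromide
Product: 3, 2-allyl-2-methylcyclohexane-1,3-dione
Conditions: 1 M NaOH (aq), rt
Reagents that add atoms: none beyond reactant 2
Why: C-allylation of the 1,3-dione enolate with a soft allylic electrophile; the product is prochiral with no stereocentre.

**Step 2**
Reactants: 3
Product: 4, (2S,3S)-2-allyl-3-hydroxy-2-methylcyclohexan-1-one (OH trans to CH3)
Conditions: ketoreductase (KRED, NADPH-dependent), NADP+ (cat.), i-PrOH, pH 7 phosphate buffer, 30 °C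
Reagents that add atoms: none (H only)
Why: Enzymatic desymmetrising carbonyl reduction; the KRED distinguishes the two enantiotopic C=O groups and their faces, setting the quaternary centre (future C5) and the carbinol (future C4) together, in the same sense as the classical yeast reduction of this dione.

**Step 3**
Reactants: 4
Product: 5, (2S,3S)-2-allyl-3-(tert-butyldimethylsilyloxy)-2-methylcyclohexan-1-one
Conditions: TBSOTf, 2,6-lutidine, CH2Cl2, −78 → 0 °C
Reagents that add atoms: TBSOTf, CC(C)(C)[Si](C)(C)OS(=O)(=O)C(F)(F)F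
Why: Silylation of the hindered secondary alcohol prevents retro-aldol and masks the future C4 carbonyl.

**Step 4**
Reactants: 5
Product: 6, (2S,3S)-3-(TBSO)-2-(3-hydroxypropyl)-2-methylcyclohexan-1-one
Conditions: 9-BBN, THF, 0 °C → rt; then NaOH, 30% H2O2, 0 °C
Reagents that add atoms: hydrogen peroxide, OO (supplies the hydroxyl O)
Why: Anti-Markovnikov hydroboration–oxidation; 9-BBN reacts much faster with the terminal alkene than with the hindered α-quaternary ketone.

**Step 5**
Reactants: 6
Product: 7, 3-[(1S,2S)-2-(TBSO)-1-methyl-6-oxocyclohexyl]propanal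
Conditions: Dess–Martin periodinane, NaHCO3, CH2Cl2, rt
Reagents that add atoms: none
Why: Neutral Dess–Martin oxidation of the primary alcohol; no base, so no aldol side reaction.

**Step 6**
Reactants: 7; 8, ethyl diazoacetate
Product: 9, ethyl 5-[(1S,2S)-2-(TBSO)-1-methyl-6-oxocyclohexyl]-3-oxopentanoate
Conditions: SnCl2 (10 mol%), CH2Cl2, rt
Reagents that add atoms: none beyond reactant 8
Why: Roskamp homologation converts the aldehyde into a β-keto ester; the hindered ring ketone does not react.

**Step 7**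
Reactants: 9
Product: 10, ethyl (4aR,5S)-5-(TBSO)-4a-methyl-2-oxo-2,3,4,4a,5,6,7,8-octahydronaphthalene-1-carboxylate (Δ9,10 enone ester, 4β-OTBS, 5α-CH3)
Conditions: piperidine, AcOH (cat.), toluene, reflux, Dean–Stark
Reagents that add atoms: none
Why: Intramolecular Knoevenagel condensation of the active methylene onto the only ring ketone closes six-membered ring B (Nazarov-annulation type); no new stereocentre.

**Step 8**
Reactants: 10
Product: 11, ethyl (4aR,5S,8aS)-5-(TBSO)-4a-methyl-2-oxodecahydronaphthalene-1-carboxylate (cis-fused, 10α-H; C9 as epimer/enol mixture)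
Conditions: H2 (1 atm), 10% Pd/C, Et3N (cat.), EtOAc, rt
Reagents that add atoms: none (H only)
Why: Heterogeneous syn-hydrogenation of the alkylidene β-keto ester; as with Δ4-3-keto decalins in basic medium, H adds to C10 syn to the angular methyl, and the 4β-OTBS shields the other face, giving the cis ring fusion.

**Step 9**
Reactants: 12, 4,6-dibromobenzene-1,3-diol
Product: 13, 1,5-dibromo-2,4-bis(methoxymethoxy)benzene
Conditions: MOMCl, i-Pr2NEt, CH2Cl2, 0 °C → rt
Reagents that add atoms: chloromethyl methyl ether, COCCl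
Why: Standard O-alkylation of both phenols as MOM ethers, which later direct lithiation.

**Step 10**
Reactants: 13
Product: 14, 1,5-dimethoxy-2,4-bis(methoxymethoxy)benzene
Conditions: NaOMe, CuI (cat.), MeOH/DMF, 110 °C
Reagents that add atoms: sodium methoxide, C[O-].[Na+]
Why: Copper-catalysed Ullmann-type methoxylation of both equivalent aryl bromides.

**Step 11**
Reactants: 14
Product: 15, 3,5-dimethoxy-2,6-bis(methoxymethoxy)benzaldehyde
Conditions: n-BuLi, TMEDA, THF, −20 → 0 °C; then DMF
Reagents that add atoms: N,N-dimethylformamide, CN(C)C=O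
Why: Directed ortho-metalation at the position flanked by two OMOM groups (stronger directors than OMe), then formylation.

**Step 12**
Reactants: 15
Product: 16, [3,5-dimethoxy-2,6-bis(methoxymethoxy)phenyl]methanol
Conditions: NaBH4, MeOH, 0 °C
Reagents that add atoms: none (H only)
Why: Simple hydride reduction of the aldehyde.

**Step 13**
Reactants: 16
Product: 17, 3-(bromomethyl)-1,5-dimethoxy-2,4-bis(methoxymethoxy)benzene (used at once)
Conditions: CBr4, PPh3, 2,6-lutidine, CH2Cl2, 0 °C
Reagents that add atoms: carbon tetrabromide, BrC(Br)(Br)Br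
Why: Appel bromination under non-acidic conditions preserves the MOM ethers.

**Step 14**
Reactants: 11; 17
Product: 18, ethyl ester of the cis-decalin 8-oxo-9-carboxylate with 9α-CH2Ar(MOM), 9β-CO2Et, 4β-OTBS, 5α-CH3, 10α-H
Conditions: NaH, THF/DMF, 0 °C; then 17, Bu4NI (cat.), rt → 40 °C
Reagents that add atoms: none beyond reactant 17
Why: Regiospecific C-alkylation of the β-keto ester enolate; the benzyl bromide enters C9 from the convex α-face of the cis-decalin (syn to 10-H, anti to the ring-A C1 methylene), setting the quaternary centre.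

**Step 15**
Reactants: 18
Product: 19, the 8-methylene analogue of 18 (C8=CH2, ester retained)
Conditions: Zn, CH2Br2, TiCl4, THF/CH2Cl2, 0 °C → rt (Takai–Lombardo)
Reagents that add atoms: dibromomethane, BrCBr
Why: Non-basic titanium methylenation converts the hindered ketone, not the ester, and cannot trigger retro-Claisen cleavage.

**Step 16**
Reactants: 19
Product: 20, the 9β-hydroxymethyl compound (homoallylic alcohol: 9β-CH2OH, 9α-CH2Ar(MOM), C8=CH2, 4β-OTBS)
Conditions: LiAlH4, THF, 0 °C → rt
Reagents that add atoms: none (H only)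
Why: Hydride reduction of the neopentyl ester gives the alcohol that will direct the next step.

**Step 17**
Reactants: 20
Product: 21, the 8α-methyl compound (8β-H, 8α-CH3, 9β-CH2OH, 9α-CH2Ar(MOM), 4β-OTBS)
Conditions: [Ir(cod)(PCy3)(py)]PF6 (10 mol%), H2 (1 atm), CH2Cl2, rt
Reagents that add atoms: none (H only)
Why: Hydroxyl-directed (Crabtree) hydrogenation; iridium bound to the 9β-CH2OH delivers H2 to the β-face of the 8-methylene (the α-face is also blocked by the 9α-benzyl), so the new methyl is α.

**Step 18**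
Reactants: 21
Product: 22, the 9β-formyl compound
Conditions: Dess–Martin periodinane, NaHCO3, CH2Cl2, rt
Reagents that add atoms: none
Why: Mild oxidation of the neopentyl alcohol; the aldehyde has no α-H, so nothing can epimerise.

**Step 19**
Reactants: 22
Product: 23, (4S,5R,8R,9R,10S)-9-[Ar(MOM)-methyl]-5,8,9-trimethyldecalin-4-ol (9β-CH3 now in place, free 4β-OH)
Conditions: N2H4·H2O, KOH, diethylene glycol, 130 → 200 °C (the TBS ether is cleaved under these conditions; any remainder removed with TBAF on the crude)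
Reagents that add atoms: none (H only)
Why: Wolff–Kishner (Huang–Minlon) reduction turns the hindered aldehyde into the C9 methyl; MOM and methyl aryl ethers are base-stable.

**Step 20**
Reactants: 23
Product: 24, the corresponding decalin-4-one
Conditions: Dess–Martin periodinane, NaHCO3, CH2Cl2, rt
Reagents that add atoms: none
Why: Oxidation of the secondary alcohol; the adjacent C5 is quaternary, so no stereocentre is at risk.

**Step 21**
Reactants: 24
Product: 25, (5R,8R,9R,10S)-9-[Ar(MOM)-methyl]-5,8,9-trimethyl-4-methylidenedecalin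
Conditions: Ph3PCH3Br, KOt-Bu, toluene, 90 °C
Reagents that add atoms: methyltriphenylphosphonium bromide, C[P+](c1ccccc1)(c1ccccc1)c1ccccc1.[Br-]
Why: Wittig methylenation of the hindered α-quaternary ketone installs the exocyclic alkene, after all hydrogenations are finished.

**Step 22**
Reactants: 25
Product: 26, 2-{[(1R,2R,4aR,8aS)-1,2,4a-trimethyl-5-methylidenedecahydronaphthalen-1-yl]methyl}-4,6-dimethoxybenzene-1,3-diol
Conditions: ZnBr2, n-PrSH, CH2Cl2, 0 °C, 15 min
Reagents that add atoms: none
Why: Fast, mild Lewis acid/thiol cleavage of the aryl MOM ethers avoids protic acid that could isomerise or cyclise the exocyclic alkene.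

**Step 23**
Reactants: 26
Product: 27, target, 2-hydroxy-5-methoxy-3-{[(1R,2R,4aR,8aS)-1,2,4a-trimethyl-5-methylidenedecahydronaphthalen-1-yl]methyl}cyclohexa-2,5-diene-1,4-dione
Conditions: (NH4)2Ce(NO3)6, MeCN/H2O, 0 °C, 10 min
Reagents that add atoms: water, O (replaces one OCH3 as a quinone carbonyl oxygen)
Why: Oxidative demethylation of a p-methoxyphenol to the p-quinone; because the arene is symmetric, every oxidation pathway converges on the single 2-hydroxy-5-methoxy-3-alkylquinone.

---

**Compound list**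

1 | 2-methylcyclohexane-1,3-dione | CC1C(=O)CCCC1=O | starting material
2 | allyl bromide | C=CCBr | starting material
3 | 2-allyl-2-methylcyclohexane-1,3-dione | C=CCC1(C)C(=O)CCCC1=O | intermediate
4 | (2S,3S)-2-allyl-3-hydroxy-2-methylcyclohexan-1-one | O[C@H]1CCCC(=O)[C@@]1(C)CC=C | intermediate
5 | (2S,3S)-2-allyl-3-(TBSO)-2-methylcyclohexan-1-one | CC(C)(C)[Si](C)(C)O[C@H]1CCCC(=O)[C@@]1(C)CC=C | intermediate
6 | (2S,3S)-3-(TBSO)-2-(3-hydroxypropyl)-2-methylcyclohexan-1-one | CC(C)(C)[Si](C)(C)O[C@H]1CCCC(=O)[C@@]1(C)CCCO | intermediate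
7 | 3-[(1S,2S)-2-(TBSO)-1-methyl-6-oxocyclohexyl]propanal | CC(C)(C)[Si](C)(C)O[C@H]1CCCC(=O)[C@@]1(C)CCC=O | intermediate
8 | ethyl diazoacetate | CCOC(=O)C=[N+]=[N-] | starting material
9 | ethyl 5-[(1S,2S)-2-(TBSO)-1-methyl-6-oxocyclohexyl]-3-oxopentanoate | CC(C)(C)[Si](C)(C)O[C@H]1CCCC(=O)[C@@]1(C)CCC(=O)CC(=O)OCC | intermediate
10 | ethyl (4aR,5S)-5-(TBSO)-4a-methyl-2-oxo-2,3,4,4a,5,6,7,8-octahydronaphthalene-1-carboxylate | CC(C)(C)[Si](C)(C)O[C@H]1CCCC2=C(C(=O)OCC)C(=O)CC[C@@]12C | intermediate
11 | ethyl (4aR,5S,8aS)-5-(TBSO)-4a-methyl-2-oxodecahydronaphthalene-1-carboxylate (cis-fused) | CC(C)(C)[Si](C)(C)O[C@H]1CCC[C@H]2C(C(=O)OCC)C(=O)CC[C@@]12C | intermediate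
12 | 4,6-dibromobenzene-1,3-diol | Oc1cc(O)c(Br)cc1Br | starting material
13 | 1,5-dibromo-2,4-bis(methoxymethoxy)benzene | COCOc1cc(OCOC)c(Br)cc1Br | intermediate
14 | 1,5-dimethoxy-2,4-bis(methoxymethoxy)benzene | COCOc1cc(OCOC)c(OC)cc1OC | intermediate
15 | 3,5-dimethoxy-2,6-bis(methoxymethoxy)benzaldehyde | O=Cc1c(OCOC)c(OC)cc(OC)c1OCOC | intermediate
16 | [3,5-dimethoxy-2,6-bis(methoxymethoxy)phenyl]methanol | OCc1c(OCOC)c(OC)cc(OC)c1OCOC | intermediate
17 | 3-(bromomethyl)-1,5-dimethoxy-2,4-bis(methoxymethoxy)benzene | BrCc1c(OCOC)c(OC)cc(OC)c1OCOC | intermediate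
18 | cis-decalin 8-oxo ester: 9α-CH2Ar(MOM), 9β-CO2Et, 4β-OTBS, 5α-CH3, 10α-H | CC(C)(C)[Si](C)(C)O[C@H]1CCC[C@H]2[C@](C(=O)OCC)(Cc3c(OCOC)c(OC)cc(OC)c3OCOC)C(=O)CC[C@@]12C | intermediate
19 | 8-methylene analogue of 18 | CC(C)(C)[Si](C)(C)O[C@H]1CCC[C@H]2[C@](C(=O)OCC)(Cc3c(OCOC)c(OC)cc(OC)c3OCOC)C(=C)CC[C@@]12C | intermediate
20 | 9β-hydroxymethyl-8-methylene compound | CC(C)(C)[Si](C)(C)O[C@H]1CCC[C@H]2[C@](CO)(Cc3c(OCOC)c(OC)cc(OC)c3OCOC)C(=C)CC[C@@]12C | intermediate
21 | 8α-methyl-9β-hydroxymethyl compound | CC(C)(C)[Si](C)(C)O[C@H]1CCC[C@H]2[C@](CO)(Cc3c(OCOC)c(OC)cc(OC)c3OCOC)[C@H](C)CC[C@@]12C | intermediate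
22 | 8α-methyl-9β-formyl compound | CC(C)(C)[Si](C)(C)O[C@H]1CCC[C@H]2[C@](C=O)(Cc3c(OCOC)c(OC)cc(OC)c3OCOC)[C@H](C)CC[C@@]12C | intermediate
23 | (4S,5R,8R,9R,10S)-9-[Ar(MOM)-methyl]-5,8,9-trimethyldecalin-4-ol | O[C@H]1CCC[C@H]2[C@](C)(Cc3c(OCOC)c(OC)cc(OC)c3OCOC)[C@H](C)CC[C@@]12C | intermediate
24 | (5R,8R,9R,10S)-9-[Ar(MOM)-methyl]-5,8,9-trimethyldecalin-4-one | O=C1CCC[C@H]2[C@](C)(Cc3c(OCOC)c(OC)cc(OC)c3OCOC)[C@H](C)CC[C@@]12C | intermediate
25 | (5R,8R,9R,10S)-9-[Ar(MOM)-methyl]-5,8,9-trimethyl-4-methylidenedecalin | C=C1CCC[C@H]2[C@](C)(Cc3c(OCOC)c(OC)cc(OC)c3OCOC)[C@H](C)CC[C@@]12C | intermediate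
26 | 2-{[(1R,2R,4aR,8aS)-1,2,4a-trimethyl-5-methylidenedecahydronaphthalen-1-yl]methyl}-4,6-dimethoxybenzene-1,3-diol | C=C1CCC[C@H]2[C@](C)(Cc3c(O)c(OC)cc(OC)c3O)[C@H](C)CC[C@@]12C | intermediate
27 | CID71726091, (5R,8R,9R,10S)-5,8-di-epi-ilimaquinone | C=C1CCC[C@H]2[C@](C)(CC3=C(O)C(=O)C=C(OC)C3=O)[C@H](C)CC[C@@]12C | target

---

**Step count**
- Total: 23 steps.
- Longest linear sequence: 18 steps (steps 1–8, then 14–23); the aryl bromide branch is 5 steps (9–13).

**Three steps most likely to fail**
1. **Step 14 (benzylation to the C9 quaternary centre).** Risks are O-alkylation, low conversion with the hindered, labile bromide, or poor face selectivity. Fallback: alkylate 11 with a small electrophile (benzyloxymethyl chloride) from the same convex face and carry C11 as CH2OBn through steps 15–19. Then debenzylate, oxidise to the neopentyl aldehyde, add the aryllithium made from 14, and deoxygenate the benzylic alcohol (Barton–McCombie), so the aryl–C11 bond is formed by carbonyl addition instead of enolate alkylation.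
2. **Step 17 (directed hydrogenation setting C8).** Risks are catalyst inhibition by the polyether arene or incomplete direction. Fallback: radical hydrogen-atom-transfer hydrogenation of 20 or its silyl ether (Mn(dpm)3, PhSiH3, TBHP), which gives the more stable product. In the conformer with equatorial 4β-OTBS, the 8α-methyl is equatorial whereas 8β-methyl would be syn-axial to C1.
3. **Step 8 (cis-selective hydrogenation of the enone ester).** The risk is a significant amount of trans-fused product.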